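Labels used throughout: u = upper epiafzelechin unit (rings A, B, C), l = lower catechin unit (rings D, E, F), with flavan numbering.

## The problem

- Gambiriin C (23) is a 4β→8 biflavanoid. The upper unit (2R,3R,4R) is bonded through C4(u) to C8(l) of a lower (+)-catechin unit (2R,3S).
- The two lower stereocentres come with commercial catechin, but they lie too far from ring C to steer it. C3(u) and C4(u) therefore need an external chiral controller. After that, C4 can hold C3 trans by equilibration, and C3 can direct C2 by chelation.
- The upper pattern is 2,3-cis and 3,4-trans, which is not the relaxed arrangement at C2/C3. C2(u) must therefore be fixed by a stereospecific event, not by equilibration.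
- The C4(u)–C8(l) bond is doubly benzylic between two phloroglucinol-type rings and ionises in acid. Making it by flavanyl cation chemistry meets two nucleophilic carbons (C6, C8) on each of rings A and D, which invites regioisomers and oligomers.
- Seven phenols and two secondary alcohols make the free compound sensitive to base, air and oxidants. All of them must stay masked until a neutral last step.
- The enabling feature is ring A. C4a, C5, C6, C7, C8 and C8a, with oxygen on C5, C7 and C8a, form the aromatic tautomer of cyclohexane-1,3,5-trione. Lowering C7 by one oxidation level gives a 5-oxygenated cyclohexane-1,3-dione in which C4a is the only nucleophilic carbon and O1 is an acidic enol oxygen.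
- Such a dione can take up C4(u) as an aldehyde carbon and C3(u)–C2(u) as an enamine in a single operation.

## Retrosynthesis

**23 ⇒ 22.** Seven O–benzyl bonds are cut. Benzyl is preferred to methyl, whose removal needs Lewis acids that break C4(u)–C8(l), and to acyl groups, which would not survive the organolithium steps. The precursor 22 is no simpler in skeleton, but it is stable to handling. The forward step must be neutral and must leave the C2–O1 and C4–C8 benzylic bonds alone.

**22 ⇒ 21 ⇒ 20 ⇒ 19.** No skeletal bond is cut.
- Ring A is written as its 5,7-diketo tautomer 21, reduced at C7 to carbinol 20 and masked as silyl ether 19.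
- This reading is chosen over keeping ring A aromatic because it removes the C6/C8 ambiguity and turns O1 into the oxygen of a vinylogous acid.
- The forward reaction is a β-hydroxy ketone oxidation that must outrun β-elimination, after which tautomerisation is spontaneous.

**19 ⇒ 18.** O1(u)–C2(u) is cut.
- An SN2 closure transfers the configuration of an open-chain carbinol.
- Since 2,3-cis corresponds to a syn O1/O3 relation along the Ar–C2–C3–C4 chain, the (2S)-anti carbinol 18 and clean inversion are required.

**18 ⇒ 17 ⇒ 14 + 15 (through 16).** The C2(u)–H bond and then C2(u)–C1′(u) are cut.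
- Passing through ketone 17 lets the 3-benzyloxy group set C2 by chelation. That is more dependable than adding an aryl metal to an α-alkoxy aldehyde, where chelation gives the wrong (syn) carbinol.
- Ring B becomes the commercial bromide 15.
- An N-methoxy-N-methyl amide 14 is chosen as acyl donor rather than the lactone 13. The enol lactone would release the ketone during the addition and invite a second attack.

**14 ⇒ 13 ⇒ 12.** The amide C–N bond is cut back to enol lactone 13, and C2 is reduced to lactol 12.
- This admits that ring C is closed, opened and closed again.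
- The first closure drives the C3–C4 bond formation to completion and provides the cyclic frame in which C3 settles trans to C4.
- The forward steps are a lactol oxidation and the aminolysis of an activated ester.

**12 ⇒ 11 ⇒ 4 + 9 + 10.** C4(u)–C4a(u), C3(u)–C4(u) and O1(u)–C2(u) are cut together.
- Cutting C4(u)–C8(l) instead leads back to cation chemistry and its site problems.
- Cutting only C3–C4 and O1–C2 leaves a sensitive diarylmethanol to be made separately.
- The triple cut gives an achiral dione 4, an aldehyde 9 that holds the whole lower unit, and the two-carbon aldehyde 10.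
- The forward reaction must choose between two aldehydes, stop at one dione per aldehyde, and set C3 and C4 under the control of a chiral secondary amine.

**9 ⇒ 8 ⇒ 7 ⇒ 6 ⇒ 5.** C8(l)–CHO is cut. Bromination of the perbenzyl ether 6 is selective for C8, and bromine–lithium exchange carries that selectivity into the formyl group. Direct formylation would leave a C6/C8 question open. All stereocentres of 5 are retained.

**4 ⇒ 3 ⇒ 2 ⇒ 1.** The O–Si bond is cut, and ring A is re-aromatised on paper to phloroglucinol 1. Partial hydrogenation gives the dione oxidation level in one step from a bulk chemical. The forward steps must avoid acid-induced dehydration of 2.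

## Roads not taken

**Alternative 1:** The cut runs through ring D at C8(l)–C8a(l) and C6(l)–C7(l).
- *Key step:* a 4β-(triisopropylsilyloxyethynyl)epiafzelechin ether A1 and the 3-benzyloxycyclobutenone A2, which carries C2(l)–C4(l) as a syn-diol acetonide, would be heated together (Danheiser benzannulation). The cyclobutenone opens to a vinylketene, which adds to the siloxyalkyne. A second ring opening and a 6π closure then give phenol A3.
- *Merits:* the pentasubstituted ring D is assembled with no C6/C8 ambiguity. The conditions are neutral and reagent-free. The reaction type is established for siloxyalkynes, which the chosen key step cannot claim.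
- *Weak points:*
  - A1 presupposes a finished upper unit with all three stereocentres and a fragile ynol ether on a hindered secondary carbon.
  - A2 needs a multistep synthesis.
  - C2(l) and C3(l), available for nothing in 5, have to be rebuilt by asymmetric dihydroxylation.
  - Ring F is still open after the key step and needs acetonide removal and an invertive closure.
- *Comparison:* alternative 1 is better in precedent and in regiochemical certainty. The chosen plan gets the same certainty from the C8 bromination of 6. It also buys the whole lower unit and makes two upper stereocentres in the step that installs C4(u).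

**Alternative 2:** The cut is C4(l)–C4a(l).
- *Key step:* in a strongly hydrogen-bonding fluorinated alcohol, or with a cationic gold catalyst, ring D of the 1-aryl-2,3-epoxypropyl ether A4 would attack the terminal epoxide carbon in a 6-endo opening. This closes ring F and gives A5.
- *Merits:* C2(l) and C3(l) are carried stereospecifically. The cyclisation type is known for chroman-3-ols. The free 3(l)-hydroxyl of A5 would allow selective acylation, which the chosen plan does not offer.
- *Weak points:*
  - The step solves the part of the molecule that can be bought.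
  - A4 already contains the interflavan bond, ring C and a threefold differentiated ring D, so the hard problems are only moved upstream.
  - The C2(l)–O bond of A4 is a 3,4-dialkoxybenzylic aryl ether, and C4(u)–C8(l) sits next to an aromatic ring A. Both can ionise in the promoting medium.
  - A 5-exo opening competes.
- *Comparison:* the key step is safer than the chosen one, but the route is clearly longer. It also leaves the control of C2(u), C3(u) and C4(u) unanswered.

**Alternative 3:** The cuts are C3(u)–C4(u) and O1(u)–C2(u), with ring A aromatic from the start.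
- *Key step:* diarylmethanol A6 would lose water to an ortho-quinone methide. The enamine of 10 with the same type of chiral amine attacks it at C4(u), and the phenol then closes lactol A7.
- *Merits:* this is the closest relative of the chosen plan and is better in two respects. Enamine additions to ortho-quinone methides are a known reaction class. Ring A needs no redox correction, which saves the desilylation and the oxidation.
- *Weak points:*
  - C4(u)–C4a(u) must be made beforehand from a phloroglucinol with one free and two benzylated oxygens, which costs differentiation steps.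
  - A6 carries two trioxygenated aryl groups on one carbinol carbon, so it is very acid-labile. Its quinone methide is strongly stabilised and correspondingly sluggish and reversible.
  - The later invertive closure onto C2(u) must use a hindered, weakly acidic phenol.
- *Comparison:* the chosen plan forms three bonds instead of two in the step. It uses a symmetric carbon nucleophile that needs no differentiation, and it has an enol oxygen of carboxylic-acid-like acidity for the second ring closure. The price is two extra steps and an untested key reaction.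

Key step: step 6

Assumption: C7(u) in 12–14 and 17–20, and the corresponding element in 11, is carried as a mixture of epimers and left undefined in the SMILES. Lactol 12 is drawn as its 2,3-trans anomer although both anomers are expected. The descriptor at C4(u) reads S while ring A is a dione or vinylogous ester and R once ring A is aromatic, without any change in geometry.

## Steps

Step 1
Reactants: 1 phloroglucinol
Product: 2 5-hydroxycyclohexane-1,3-dione (dihydrophloroglucinol)
Conditions: H2 (3–4 bar), Rh/Al2O3 (5 wt %), NaOH (1 equiv), H2O, rt; then HCl to pH 3, 0 °C, lyophilise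
Reagents that add atoms: none
Why: Known partial heterogeneous hydrogenation of the phloroglucinolate monoanion, which reacts as its keto tautomer and stops after one equivalent of H2 because the product is a stabilised 1,3-dione enolate. Cold, brief acidification avoids the acid-catalysed dehydration to resorcinol.

Step 2
Reactants: 2 5-hydroxycyclohexane-1,3-dione
Product: 4 5-(tert-butyldimethylsilyloxy)cyclohexane-1,3-dione, via bis-silyl ether 3 (not isolated)
Conditions: TBSCl (2.3 equiv), imidazole, DMF, 0 °C to rt; then aq citric acid, THF, 0 °C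
Reagents that add atoms: tert-butyldimethylsilyl chloride, CC(C)(C)[Si](C)(C)Cl
Why: Imidazole-promoted silylation caps both the carbinol and the enol. The enol silyl ether of 3 is a vinylogous silyl ester and is hydrolysed selectively by mild aqueous acid, while the alkyl silyl ether stays.

Step 3
Reactants: 5 (+)-catechin
Product: 6 3,5,7,3',4'-penta-O-benzyl-(+)-catechin
Conditions: NaH (6 equiv), BnBr (6 equiv), DMF, −20 °C to rt
Reagents that add atoms: benzyl bromide, BrCc1ccccc1
Why: Williamson etherification of four phenols and the secondary alcohol in one operation. Low temperature and benzyl bromide present from the start cap each phenoxide as it forms, which suppresses C-benzylation and ring-opening epimerisation at C2.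

Step 4
Reactants: 6 penta-O-benzylcatechin
Product: 7 8-bromo-3,5,7,3',4'-penta-O-benzylcatechin
Conditions: NBS (1.0 equiv), CH2Cl2, −78 to 0 °C
Reagents that add atoms: N-bromosuccinimide, O=C1CCC(=O)N1Br
Why: Electrophilic aromatic bromination. In 5,7-di-O-benzylflavans C8 is the most nucleophilic position, and one equivalent of NBS at low temperature is the established entry to the 8-bromide.

Step 5
Reactants: 7 8-bromo-penta-O-benzylcatechin
Product: 9 penta-O-benzylcatechin-8-carbaldehyde, via 8-lithiocatechin ether 8 (not isolated)
Conditions: n-BuLi, THF, −78 °C; DMF, −78 °C to rt; then 1 M HCl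
Reagents that add atoms: N,N-dimethylformamide, CN(C)C=O
Why: Bromine–lithium exchange followed by formylation with DMF (Bouveault aldehyde synthesis). Exchange at −78 °C is faster than benzylic deprotonation, and the 8-lithio species of benzylated flavans is a known nucleophile.

Step 6
Reactants: 4 5-(tert-butyldimethylsilyloxy)cyclohexane-1,3-dione; 9 penta-O-benzylcatechin-8-carbaldehyde; 10 benzyloxyacetaldehyde
Product: 12 (2R,3R,4S)-3-benzyloxy-2-hydroxy-4-(penta-O-benzylcatechin-8-yl)-7-(tert-butyldimethylsilyloxy)-2,3,4,6,7,8-hexahydrochromen-5-one (3,4-trans lactol; C7 epimers), via alkylidenedione 11 (not isolated)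
Conditions: (S)-α,α-diphenylprolinol trimethylsilyl ether (20 mol %), PhCO2H (20 mol %), toluene, rt, 4 and 9 (1.1 equiv) first; then 10 (1.5 equiv) by syringe pump, 0 °C; SiO2, wet CH2Cl2
Reagents that add atoms: none
Why: Proposed new method: the acidic dione 4, whose only nucleophilic carbon is C2 (the future C4a(u)), condenses with the hindered, electron-rich aldehyde 9 under amine/carboxylic acid catalysis to the push–pull alkylidenedione 11 (C4–C4a), and 10 is withheld until then because it is the more electrophilic aldehyde, while any 2:1 dione adduct remains a reversible reservoir of 11. Aldehyde 10 then forms the (E)-enamine with the catalyst, whose β-carbon attacks C4 of the 1-oxadiene 11 (C3–C4) either stepwise as a Michael addition or as an inverse-electron-demand hetero-Diels–Alder reaction, and the water released earlier hydrolyses the iminium ion or N,O-aminal and returns the amine. The enol oxygen of the dione adds to the liberated aldehyde in a 6-exo-trig closure (O1–C2), which forms ring C as the lactol and pulls the reversible Michael step forward; both enol oxygens give the same constitution. The closest known reaction types are the domino Knoevenagel–hetero-Diels–Alder reaction of 1,3-diones, aldehydes and enol ethers and the diarylprolinol silyl ether catalysed Michael–hemiacetalisation of aldehydes with electron-poor oxadienes; the three-component form with an α-alkoxy aldehyde and a di-ortho-substituted aryl aldehyde is untested. C3(u) is controlled by the CPh2(OSiMe3) group, which blocks one enamine face, so that the (S)-catalyst should give 3R as it does in the spatially equivalent additions of aldehydes to nitroalkenes. C4(u) follows from the synclinal (endo) approach of acceptor and enamine, which gives the syn adduct, that is the 3,4-trans ring, and any 3,4-cis material can drain to trans by amine-mediated epimerisation at C3 of the ring-opened aldehyde. The anomeric centre and C7 are left uncontrolled because both become trigonal later. The step needs chemoselectivity between the two aldehydes (order of addition), mono- over double addition of the dione (slight excess of 9, crowding at C4) and survival of the β-silyloxy group (only weak bases, dione held as its C2 enol).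

Step 7
Reactants: 12 lactol
Product: 13 (3R,4S)-3-benzyloxy-4-(penta-O-benzylcatechin-8-yl)-7-(tert-butyldimethylsilyloxy)-4,6,7,8-tetrahydro-3H-chromene-2,5-dione (enol lactone; C7 epimers)
Conditions: Dess–Martin periodinane, CH2Cl2, 0 °C to rt
Reagents that add atoms: none
Why: Standard lactol-to-lactone oxidation under near-neutral conditions that spare silyl and benzyl ethers. It removes the anomeric centre, and C3 stays in its favoured trans relation to C4.

Step 8
Reactants: 13 enol lactone
Product: 14 N-methoxy-N-methylamide of (C3(u) R, C4(u) S)-2-benzyloxy-3-[4-(tert-butyldimethylsilyloxy)-2-hydroxy-6-oxocyclohex-1-enyl]-3-(penta-O-benzylcatechin-8-yl)propanoic acid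
Conditions: MeNH(OMe)·HCl, Et3N, CH2Cl2, 0 °C to rt; cold 0.5 M HCl wash
Reagents that add atoms: N,O-dimethylhydroxylamine (freed from its hydrochloride), CNOC
Why: Aminolysis of an activated ester: 13 is the enol ester of a 1,3-dione, whose leaving group is about as good as a carboxylate, so the free amine opens it at the acyl carbon without an aluminium amide. The product is a Weinreb amide with the dione unmasked.

Step 9
Reactants: 14 Weinreb amide; 15 4-benzyloxybromobenzene
Product: 17 (C3(u) R, C4(u) S)-2-benzyloxy-1-(4-benzyloxyphenyl)-3-[4-(tert-butyldimethylsilyloxy)-2-hydroxy-6-oxocyclohex-1-enyl]-3-(penta-O-benzylcatechin-8-yl)propan-1-one, via 4-benzyloxyphenyllithium 16 (not isolated)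
Conditions: 15, n-BuLi, THF, −78 °C (16, 2.5 equiv); add 14, −78 °C; cold 0.5 M HCl
Reagents that add atoms: none
Why: Weinreb ketone synthesis. The first equivalent of 16 deprotonates the dione, whose enolate is inert to nucleophiles and cannot lose the silyloxy group by E1cB. The second equivalent gives the chelated tetrahedral adduct, which prevents over-addition and C3 enolisation until the cold quench.

Step 10
Reactants: 17 aryl ketone
Product: 18 (C2(u) S, C3(u) R, C4(u) S)-2-benzyloxy-1-(4-benzyloxyphenyl)-3-[4-(tert-butyldimethylsilyloxy)-2-hydroxy-6-oxocyclohex-1-enyl]-3-(penta-O-benzylcatechin-8-yl)propan-1-ol (2,3-anti)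
Conditions: Zn(BH4)2 (2 equiv), Et2O/CH2Cl2, −78 to −30 °C; aq NH4Cl
Reagents that add atoms: none
Why: Chelation-controlled (Cram chelate) reduction of an α-alkoxy ketone: zinc bridges the ketone oxygen and the 3-benzyloxy group, and hydride enters from the side of H3 to give the anti, (2S) carbinol. The enol consumes one hydride and stays protected as its zinc enolate.

Step 11
Reactants: 18 anti carbinol
Product: 19 (2R,3R,4S)-3-benzyloxy-2-(4-benzyloxyphenyl)-4-(penta-O-benzylcatechin-8-yl)-7-(tert-butyldimethylsilyloxy)-2,3,4,6,7,8-hexahydrochromen-5-one (2,3-cis, 3,4-trans; C7 epimers)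
Conditions: PPh3, DIAD, toluene, 0 °C, high dilution
Reagents that add atoms: none
Why: Intramolecular Mitsunobu etherification, a reaction known for cyclic 1,3-dione enols and for invertive flavan ring closure. The acidic enol protonates the betaine, and its oxygen displaces the oxyphosphonium group 6-exo-tet with inversion, (2S) to (2R). C-alkylation would require a cyclobutane, and the non-polar cold medium disfavours ionisation.

Step 12
Reactants: 19 silyl ether
Product: 20 (2R,3R,4S)-3-benzyloxy-2-(4-benzyloxyphenyl)-7-hydroxy-4-(penta-O-benzylcatechin-8-yl)-2,3,4,6,7,8-hexahydrochromen-5-one (C7 epimers)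
Conditions: HF·pyridine, pyridine, THF, 0 °C to rt
Reagents that add atoms: none
Why: Fluoride-mediated desilylation in a weakly acidic buffer. It avoids basic fluoride, which could trigger E1cB loss or retro-aldol opening at C7, and it is too mild to ionise the C2–O1 bond.

Step 13
Reactants: 20 β-hydroxy ketone
Product: 22 3(u),4'(u),3(l),5(l),7(l),3'(l),4'(l)-hepta-O-benzyl Gambiriin C (2R,3R,4R upper; 2R,3S lower), via 5,7-diketone tautomer 21 (not isolated)
Conditions: Dess–Martin periodinane (1.05 equiv), NaHCO3, CH2Cl2, 0 °C
Reagents that add atoms: none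
Why: Dess–Martin oxidation of a β-hydroxy ketone to a 1,3-diketone, a standard use of the reagent. Diketone 21 is the keto tautomer of a phloroglucinol monoether and enolises at once to aromatic ring A. One equivalent of oxidant and a buffer limit attack on the new phenol.

Step 14
Reactants: 22 hepta-O-benzyl Gambiriin C
Product: 23 Gambiriin C, epiafzelechin-(4β→8)-catechin
Conditions: H2 (1 atm), Pd(OH)2/C, THF/MeOH/H2O, rt
Reagents that add atoms: none
Why: Hydrogenolysis of seven benzyl ethers, the standard last step for benzylated proanthocyanidins. The neutral medium leaves the C4–C8 bond, the C2–O1 bonds and all five stereocentres untouched.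

## Compound list

1 | phloroglucinol | Oc1cc(O)cc(O)c1 | starting material
2 | 5-hydroxycyclohexane-1,3-dione | O=C1CC(O)CC(=O)C1 | intermediate
3 | 3,5-bis(tert-butyldimethylsilyloxy)cyclohex-2-en-1-one (racemic, not isolated) | O=C1C=C(O[Si](C)(C)C(C)(C)C)CC(O[Si](C)(C)C(C)(C)C)C1 | intermediate
4 | 5-(tert-butyldimethylsilyloxy)cyclohexane-1,3-dione | O=C1CC(O[Si](C)(C)C(C)(C)C)CC(=O)C1 | intermediate
5 | (+)-catechin, (2R,3S) | Oc1cc(O)c2c(c1)O[C@H](c1ccc(O)c(O)c1)[C@@H](O)C2 | starting material
6 | 3,5,7,3',4'-penta-O-benzyl-(+)-catechin | c3c(OCc5ccccc5)cc(OCc5ccccc5)c4c3O[C@H](c3ccc(OCc5ccccc5)c(OCc5ccccc5)c3)[C@@H](OCc5ccccc5)C4 | intermediate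
7 | 8-bromo-penta-O-benzylcatechin | Brc3c(OCc5ccccc5)cc(OCc5ccccc5)c4c3O[C@H](c3ccc(OCc5ccccc5)c(OCc5ccccc5)c3)[C@@H](OCc5ccccc5)C4 | intermediate
8 | 8-lithio-penta-O-benzylcatechin (not isolated) | [Li]c3c(OCc5ccccc5)cc(OCc5ccccc5)c4c3O[C@H](c3ccc(OCc5ccccc5)c(OCc5ccccc5)c3)[C@@H](OCc5ccccc5)C4 | intermediate
9 | penta-O-benzylcatechin-8-carbaldehyde | O=Cc3c(OCc5ccccc5)cc(OCc5ccccc5)c4c3O[C@H](c3ccc(OCc5ccccc5)c(OCc5ccccc5)c3)[C@@H](OCc5ccccc5)C4 | intermediate
10 | benzyloxyacetaldehyde | O=CCOCc1ccccc1 | starting material
11 | 2-[(penta-O-benzylcatechin-8-yl)methylidene]-5-(tert-butyldimethylsilyloxy)cyclohexane-1,3-dione (not isolated) | O=C1CC(O[Si](C)(C)C(C)(C)C)CC(=O)C1=Cc3c(OCc5ccccc5)cc(OCc5ccccc5)c4c3O[C@H](c3ccc(OCc5ccccc5)c(OCc5ccccc5)c3)[C@@H](OCc5ccccc5)C4 | intermediate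
12 | (2R,3R,4S)-3-benzyloxy-2-hydroxy-4-(penta-O-benzylcatechin-8-yl)-7-(tert-butyldimethylsilyloxy)-2,3,4,6,7,8-hexahydrochromen-5-one, 3,4-trans, one anomer drawn, C7 epimers | O[C@@H]2OC3=C(C(=O)CC(O[Si](C)(C)C(C)(C)C)C3)[C@H](c3c(OCc5ccccc5)cc(OCc5ccccc5)c4c3O[C@H](c3ccc(OCc5ccccc5)c(OCc5ccccc5)c3)[C@@H](OCc5ccccc5)C4)[C@H]2OCc5ccccc5 | intermediate
13 | (3R,4S)-enol lactone, 3-benzyloxy-4-(penta-O-benzylcatechin-8-yl)-7-(tert-butyldimethylsilyloxy)-4,6,7,8-tetrahydro-3H-chromene-2,5-dione | O=C2OC3=C(C(=O)CC(O[Si](C)(C)C(C)(C)C)C3)[C@H](c3c(OCc5ccccc5)cc(OCc5ccccc5)c4c3O[C@H](c3ccc(OCc5ccccc5)c(OCc5ccccc5)c3)[C@@H](OCc5ccccc5)C4)[C@H]2OCc5ccccc5 | intermediate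
14 | Weinreb amide with free dione, C3(u) R, C4(u) S | CON(C)C(=O)[C@H](OCc5ccccc5)[C@@H](c3c(OCc5ccccc5)cc(OCc5ccccc5)c4c3O[C@H](c3ccc(OCc5ccccc5)c(OCc5ccccc5)c3)[C@@H](OCc5ccccc5)C4)C1=C(O)CC(O[Si](C)(C)C(C)(C)C)CC1=O | intermediate
15 | 4-benzyloxybromobenzene | Brc1ccc(OCc2ccccc2)cc1 | starting material
16 | 4-benzyloxyphenyllithium (not isolated) | [Li]c1ccc(OCc2ccccc2)cc1 | intermediate
17 | α-benzyloxy aryl ketone with free dione, C3(u) R, C4(u) S | O=C(c1ccc(OCc5ccccc5)cc1)[C@H](OCc5ccccc5)[C@@H](c3c(OCc5ccccc5)cc(OCc5ccccc5)c4c3O[C@H](c3ccc(OCc5ccccc5)c(OCc5ccccc5)c3)[C@@H](OCc5ccccc5)C4)C1=C(O)CC(O[Si](C)(C)C(C)(C)C)CC1=O | intermediate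
18 | 2,3-anti carbinol, C2(u) S, C3(u) R, C4(u) S | O[C@@H](c1ccc(OCc5ccccc5)cc1)[C@H](OCc5ccccc5)[C@@H](c3c(OCc5ccccc5)cc(OCc5ccccc5)c4c3O[C@H](c3ccc(OCc5ccccc5)c(OCc5ccccc5)c3)[C@@H](OCc5ccccc5)C4)C1=C(O)CC(O[Si](C)(C)C(C)(C)C)CC1=O | intermediate
19 | (2R,3R,4S)-2-aryl hexahydrochromen-5-one, 7-silyl ether, 2,3-cis, 3,4-trans | c5ccccc5COc1ccc([C@H]2OC3=C(C(=O)CC(O[Si](C)(C)C(C)(C)C)C3)[C@H](c3c(OCc5ccccc5)cc(OCc5ccccc5)c4c3O[C@H](c3ccc(OCc5ccccc5)c(OCc5ccccc5)c3)[C@@H](OCc5ccccc5)C4)[C@H]2OCc5ccccc5)cc1 | intermediate
20 | (2R,3R,4S)-7-hydroxy hexahydrochromen-5-one | c5ccccc5COc1ccc([C@H]2OC3=C(C(=O)CC(O)C3)[C@H](c3c(OCc5ccccc5)cc(OCc5ccccc5)c4c3O[C@H](c3ccc(OCc5ccccc5)c(OCc5ccccc5)c3)[C@@H](OCc5ccccc5)C4)[C@H]2OCc5ccccc5)cc1 | intermediate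
21 | 5,7-diketone tautomer of 22 (not isolated) | c5ccccc5COc1ccc([C@H]2OC3=C(C(=O)CC(=O)C3)[C@H](c3c(OCc5ccccc5)cc(OCc5ccccc5)c4c3O[C@H](c3ccc(OCc5ccccc5)c(OCc5ccccc5)c3)[C@@H](OCc5ccccc5)C4)[C@H]2OCc5ccccc5)cc1 | intermediate
22 | hepta-O-benzyl Gambiriin C, free 5(u)- and 7(u)-hydroxyls | c5ccccc5COc1ccc([C@H]2Oc3cc(O)cc(O)c3[C@H](c3c(OCc5ccccc5)cc(OCc5ccccc5)c4c3O[C@H](c3ccc(OCc5ccccc5)c(OCc5ccccc5)c3)[C@@H](OCc5ccccc5)C4)[C@H]2OCc5ccccc5)cc1 | intermediate
23 | Gambiriin C | Oc1ccc([C@H]2Oc3cc(O)cc(O)c3[C@H](c3c(O)cc(O)c4c3O[C@H](c3ccc(O)c(O)c3)[C@@H](O)C4)[C@H]2O)cc1 | target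

## Step count and least certain steps

Total step count: 14 (steps 1–2 for dione 4, steps 3–5 for aldehyde 9, steps 6–14 from the union to 23).
Longest linear sequence: 12 steps (5 to 23, steps 3–14).

**Step 6 (key step).**
- *Risks:*
  - The Knoevenagel stage may be slow with a di-ortho-substituted, electron-rich aldehyde, so free dione is still present when 10 arrives and condenses with it instead.
  - A second dione may capture the alkylidenedione.
  - Aldehyde 10 may self-condense.
  - Facial selectivity at C4(u) may be poor. The aryl group is cis to one carbonyl and trans to the other, so two oxadiene geometries compete, and the remote lower stereocentres may oppose the catalyst.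
- *Fallback (known chemistry):* it sets out from 4, 9 and 10 and returns at 12.
  - Aldehyde 10 is converted with methanol and catalytic acid into benzyloxyacetaldehyde dimethyl acetal F1.
  - TMSOTf and i-Pr2NEt then convert F1 into 1-benzyloxy-2-methoxyethene F2.
  - Compounds 4, 9 and F2 are combined under ethylenediammonium diacetate catalysis in the classical domino Knoevenagel–hetero-Diels–Alder manner. This gives the 2-methoxy acetal F3 as a mixture of diastereomers.
  - Mild aqueous acid hydrolysis and amine-catalysed equilibration at C3 give 12 together with its upper-ring (3S,4R) diastereomer F4.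
  - The chiral lower unit makes the two lactols diastereomers, so 12 is separated from F4 by chromatography.
  - Absolute control is given up, and about half of the material is lost.

**Step 11.**
- *Risks:* the activated carbinol is 4-alkoxybenzylic. Ionisation ahead of displacement would erode the inversion and drift towards the 2,3-trans ring. Elimination towards C3 would destroy a stereocentre.

**Step 13.**
- *Risks:* the C7 oxygen may be lost by β-elimination from the activated carbinol, and the freshly formed, very electron-rich ring A may be over-oxidised by residual oxidant.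
- *Fallback:* it sets out from 19 and returns at 22, skipping 20 and 21.
  - Soft enolisation towards C6 (TMSOTf, Et3N, CH2Cl2, 0 °C) gives the cross-conjugated 5-trimethylsilyloxy diene F5.
  - Saegusa–Ito oxidation with Pd(OAc)2 in MeCN removes H6 and H7 through a divalent palladium enolate and β-hydride elimination.
  - The dienone tautomerises to the 7-O-silyl phenol F6.
  - Buffered fluoride (TBAF, AcOH) then gives 22.
  - No free phenol meets an electrophilic oxidant on this path.

**Step 9.**
- *Risks:* addition to a hindered amide next to a charged enolate may be sluggish, so deprotonation at C3 competes. After the quench, epimerisation at C3 or retro-Michael loss of the dione from C4 becomes possible if the ketone is kept basic or warm.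
- *Fallback:* it sets out from 12 and returns at 17, skipping 13 and 14.
  - Excess 16 at −78 °C deprotonates the lactol, which opens to the aldehyde and the dione enolate.
  - Addition of 16 to this more electrophilic carbonyl gives the C2-epimeric carbinols F7.
  - MnO2, which is selective for the 4-alkoxybenzylic alcohol, then gives 17.

**Step 10.**
- *Risks:* reversible hemiketalisation may mask the ketone. Competing chelation by the neighbouring zinc enolate may erode the anti selectivity. Slow reduction of the dione is also possible.
- *Fallback:* it sets out from 17 and returns at 18. Substrate control is replaced by reagent control in a Noyori-type transfer hydrogenation with RuCl(p-cymene)[(R,R)-TsDPEN] in HCO2H/Et3N. With acetophenone this catalyst enantiomer gives the (R)-alcohol, which is the spatial equivalent of (2S) here because the α-alkoxy carbon outranks the aryl group.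

## Further compounds

F1 | step 6 | benzyloxyacetaldehyde dimethyl acetal | COC(COCc1ccccc1)OC
F2 | step 6 | 1-benzyloxy-2-methoxyethene (E/Z mixture) | COC=COCc1ccccc1
F3 | step 6 | 3-benzyloxy-2-methoxy-4-(penta-O-benzylcatechin-8-yl)-7-(tert-butyldimethylsilyloxy)-2,3,4,6,7,8-hexahydrochromen-5-one (mixture of upper-ring diastereomers) | COC2OC3=C(C(=O)CC(O[Si](C)(C)C(C)(C)C)C3)C(c3c(OCc5ccccc5)cc(OCc5ccccc5)c4c3O[C@H](c3ccc(OCc5ccccc5)c(OCc5ccccc5)c3)[C@@H](OCc5ccccc5)C4)C2OCc5ccccc5
F4 | step 6 | (3S,4R) upper-ring diastereomer of lactol 12 (anomers, C7 epimers) | OC2OC3=C(C(=O)CC(O[Si](C)(C)C(C)(C)C)C3)[C@@H](c3c(OCc5ccccc5)cc(OCc5ccccc5)c4c3O[C@H](c3ccc(OCc5ccccc5)c(OCc5ccccc5)c3)[C@@H](OCc5ccccc5)C4)[C@@H]2OCc5ccccc5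
F5 | step 13 | 5-trimethylsilyloxy-7-(tert-butyldimethylsilyloxy) diene derived from 19 | c5ccccc5COc1ccc([C@H]2OC3=C(C(O[Si](C)(C)C)=CC(O[Si](C)(C)C(C)(C)C)C3)[C@H](c3c(OCc5ccccc5)cc(OCc5ccccc5)c4c3O[C@H](c3ccc(OCc5ccccc5)c(OCc5ccccc5)c3)[C@@H](OCc5ccccc5)C4)[C@H]2OCc5ccccc5)cc1
F6 | step 13 | 7(u)-O-tert-butyldimethylsilyl hepta-O-benzyl Gambiriin C | c5ccccc5COc1ccc([C@H]2Oc3cc(O[Si](C)(C)C(C)(C)C)cc(O)c3[C@H](c3c(OCc5ccccc5)cc(OCc5ccccc5)c4c3O[C@H](c3ccc(OCc5ccccc5)c(OCc5ccccc5)c3)[C@@H](OCc5ccccc5)C4)[C@H]2OCc5ccccc5)cc1
F7 | step 9 | C2(u)-epimeric carbinols (18 and its 2-epimer) | OC(c1ccc(OCc5ccccc5)cc1)[C@H](OCc5ccccc5)[C@@H](c3c(OCc5ccccc5)cc(OCc5ccccc5)c4c3O[C@H](c3ccc(OCc5ccccc5)c(OCc5ccccc5)c3)[C@@H](OCc5ccccc5)C4)C1=C(O)CC(O[Si](C)(C)C(C)(C)C)CC1=O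
F0 | step 10 | none | none
A1 | alternative 1 | 4β-(triisopropylsilyloxyethynyl)-3,5,7,4'-tetra-O-benzylepiafzelechin | c5ccccc5COc1ccc([C@H]2Oc3cc(OCc5ccccc5)cc(OCc5ccccc5)c3[C@H](C#CO[Si](C(C)C)(C(C)C)C(C)C)[C@H]2OCc5ccccc5)cc1
A2 | alternative 1 | 3-benzyloxy-2-(acetonide side chain)cyclobut-2-en-1-one | O=C1CC(OCc5ccccc5)=C1C[C@@H]6OC(C)(C)O[C@H]6c7ccc(OCc5ccccc5)c(OCc5ccccc5)c7
A3 | alternative 1 | hepta-O-benzyl dimer precursor, ring D as C8a(l) phenol, O7(l)-triisopropylsilyl, acetonide side chain at C4a(l) | c5ccccc5COc1ccc([C@H]2Oc3cc(OCc5ccccc5)cc(OCc5ccccc5)c3[C@H](c3c(O[Si](C(C)C)(C(C)C)C(C)C)cc(OCc5ccccc5)c(C[C@@H]6OC(C)(C)O[C@H]6c7ccc(OCc5ccccc5)c(OCc5ccccc5)c7)c3O)[C@H]2OCc5ccccc5)cc1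
A4 | alternative 2 | 1-aryl-2,3-epoxypropyl ether of the ring D phenol bound to C4(u) | c5ccccc5COc1ccc([C@H]2Oc3cc(OCc5ccccc5)cc(OCc5ccccc5)c3[C@H](c3c(OCc5ccccc5)cc(OCc5ccccc5)cc3O[C@H](c3ccc(OCc5ccccc5)c(OCc5ccccc5)c3)[C@@H]6CO6)[C@H]2OCc5ccccc5)cc1
A5 | alternative 2 | octa-O-benzyl Gambiriin C with free 3(l)-hydroxyl | c5ccccc5COc1ccc([C@H]2Oc3cc(OCc5ccccc5)cc(OCc5ccccc5)c3[C@H](c3c(OCc5ccccc5)cc(OCc5ccccc5)c4c3O[C@H](c3ccc(OCc5ccccc5)c(OCc5ccccc5)c3)[C@@H](O)C4)[C@H]2OCc5ccccc5)cc1
A6 | alternative 3 | (4,6-dibenzyloxy-2-hydroxyphenyl)(penta-O-benzylcatechin-8-yl)methanol (carbinol epimers) | OC(c1c(O)cc(OCc5ccccc5)cc1OCc5ccccc5)c3c(OCc5ccccc5)cc(OCc5ccccc5)c4c3O[C@H](c3ccc(OCc5ccccc5)c(OCc5ccccc5)c3)[C@@H](OCc5ccccc5)C4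
A7 | alternative 3 | 3,5,7-tribenzyloxy-4-(penta-O-benzylcatechin-8-yl)chroman-2-ol, 3,4-trans, one anomer drawn | O[C@@H]2Oc3cc(OCc5ccccc5)cc(OCc5ccccc5)c3[C@H](c3c(OCc5ccccc5)cc(OCc5ccccc5)c4c3O[C@H](c3ccc(OCc5ccccc5)c(OCc5ccccc5)c3)[C@@H](OCc5ccccc5)C4)[C@H]2OCc5ccccc5
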